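Readings and results are simulated for substances that don't exist; scatter was added.

1. Late in the blue run, between 15.0 min and 40.0 min, the electrophile falls at 0.00752 M/min, and I start from that slow rate.

- blue: electrophile 0.80 M; nucleophile 1.6 M; free base 1.6 M; run made earlier
- flask: electrophile 1.6 M; nucleophile 1.60 M; free base 1.60 M; time 50 min

blue run (percent of the electrophile charged)

| time / min | electrophile / % | product / % |
|---|---|---|
| 3.00 | 83.0 | 16.8 |
| 8.00 | 65.9 | 34.0 |
| 15.0 | 50.5 | 50.3 |
| 40.0 | 27.0 | 73.2 |

(readings scatter by 0.5 percentage points)

- part of the electrophile that has reacted at 50 min
- share of free nucleophile in free nucleophile and protonated nucleophile together, at 50 min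

- for acid set free the idle adduct and crystals are counted in
- as a solid, counted per litre of solution: crystals
- what was read earlier has a scatter of 0.5 percentage points, one standard deviation
- steps thought possible: nucleophile + acid set free <-> protonated nucleophile; electrophile + nucleophile -> acid set free + product; crystals <-> acid set free; nucleophile + acid set free <-> idle adduct; acid set free + free base <-> salt of the base
- the earlier runs do not show how much of nucleophile is bound; that part of a forecast is a guess

2. Over the first 3.00 min of the blue run the electrophile falls at 0.0453 M/min. Dividing by the mean [electrophile] and the charged [nucleophile] gives a rate constant, as read, of k = 0.0387 /M/min.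

3. I hold k fixed and divide the late rate by k and the mean late [electrophile]. That leaves [nucleophile] = 0.627 M, with 0.490 M of electrophile reacted.

4. So the cost, the nucleophile lost per electrophile reacted, is 1.99: one goes into product and the other, I take it, is bound by the acid set free.

5. In the flask, nucleophile and electrophile are charged about equally, so at this cost nucleophile is the limiting reagent. Its free concentration heads for zero at a knee: conversion = charged nucleophile / (cost × charged electrophile) = 50.3 %.

6. Near the knee, [electrophile] stands near 0.794 M, so the step with the electrophile, forward and by itself, halves [nucleophile] in 22.5 min, which is shorter than the 50 min allowed. I therefore commit to a conversion near the knee; how the bound nucleophile divides, the blue readings do not show.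

7. The forecast gives 51 % (48 % to 56 %) reacted and 7 % (3 % to 20 %) free, saying “conversion stalls near 50%”.

8. The flask gives 53.3 % reacted and 14.8 % free, which is 3.0 percentage points past the knee, with 6.2 % of its nucleophile unbound against 91 % of its free base.

    nucleophile + acid set free ⇌ protonated nucleophile, settled at all times (K = 97.0 /M)
    electrophile + nucleophile → acid set free + product (k = 6.80 × 10⁻⁴ /M/s)
    crystals ⇌ acid set free, rate k3*(cs3 - [acid set free]) while solid is left; crystals form when [acid set free] > cs3 (solubility = 1.10 M, k = 0.0180 /s)
    nucleophile + acid set free ⇌ idle adduct, settled at all times (K = 14.0 /M)
    acid set free + free base ⇌ salt of the base (K = 1.70 /M, k = 0.0260 /M/s)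

9. The same cost puts the knee of the neighbour flask charged with 0.40 M of nucleophile at 12.6 %, and that flask has reacted 16.5 %.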